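**Retrosynthetic overview**
- The acrylic acid C=C is made last from aldehyde 8 by Knoevenagel–Doebner condensation, which gives the free acid directly, so no ester has to be cleaved beside the acetate.
- The acetate comes from secondary alcohol 7 by acylation.
- The aryl–CH2 bond comes from an allyl–aryl coupling of Z-diol 4 with arylboronic acid 5 at the primary allylic C–O bond.
- Key step: the C4–O bond, the C1–O handle, the Z-alkene and the R stereocentre all come from one enantioselective 1,4-dioxygenation of the diene of (E)-β-ocimene 1.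
- No ring is built; the benzene ring is bought with 5.

Assumption 1: the route is written for the ligand enantiomer that gives the 4R product in step 1.
Assumption 2: commercial ocimene is used as its (E)-β isomer; the minor (Z)-β isomer cannot reach the s-cis geometry, gives a 1,2-diol and is removed by chromatography after step 1.

**Step 1**
Reactants: 1 (3E)-3,7-dimethylocta-1,3,6-triene ((E)-β-ocimene), 2 bis(pinacolato)diboron
Product: 4 (2Z,4R)-3,7-dimethylocta-2,6-diene-1,4-diol, via bis(pinacolboronate) 3 (not isolated)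
Conditions: Pt(dba)3 (3 mol%), TADDOL-derived P-phenyl phosphonite carrying four 3,5-diisopropylphenyl groups (6 mol%, enantiomer chosen for the required diene face), THF, 60 °C; then 30% H2O2, 3 M NaOH, 0 °C to rt
Reagents that add atoms: hydrogen peroxide, OO
Why: Platinum-catalysed enantioselective diene 1,4-diboration followed by boronate oxidation (net asymmetric 1,4-dihydroxylation): B–B adds to zerovalent platinum, the s-cis diene inserts to give the Z-allylic 1,4-bis(boronate) with the chiral phosphonite choosing the diene face (C4 = R), and peroxide replaces each C–B bond by C–O with retention, while the isolated trisubstituted alkene is inert.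

**Step 2**
Reactants: 4 (2Z,4R)-3,7-dimethylocta-2,6-diene-1,4-diol, 5 (5-formyl-2-methoxyphenyl)boronic acid
Product: 7 3-[(2Z,4R)-4-hydroxy-3,7-dimethylocta-2,6-dien-1-yl]-4-methoxybenzaldehyde, via cyclic aryl boronate 6 (not isolated)
Conditions: 5 (1.1 equiv), 4 Å MS, toluene, 40 °C; then Pd(PPh3)4 (5 mol%), 60 °C; pH 7 buffer work-up
Reagents that add atoms: none
Why: Proposed new method: the Z-diol and the boronic acid condense to the seven-membered dioxaborepine 6, in which boron both activates the allylic C–O bonds and carries the aryl group; zerovalent palladium ionises the less hindered primary C1–O bond, the freed boronate oxygen binds palladium and delivers the aryl group intramolecularly, and reductive elimination at the primary allyl terminus (the other terminus is fully substituted) gives the linear arene before the tertiary sigma-allyl needed for Z/E scrambling can form, the secondary C4–O bond never being broken so the stereocentre is kept; the closest known reaction type is the base-free Suzuki–Miyaura (Tsuji–Trost-type) coupling of simple allylic alcohols with arylboronic acids, not shown on an unprotected, stereodefined Z-ene-1,4-diol where two allylic C–O bonds compete.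

**Step 3**
Reactants: 7 3-[(2Z,4R)-4-hydroxy-3,7-dimethylocta-2,6-dien-1-yl]-4-methoxybenzaldehyde
Product: 8 (2Z,4R)-1-(5-formyl-2-methoxyphenyl)-3,7-dimethylocta-2,6-dien-4-yl acetate
Conditions: Ac2O (1.5 equiv), pyridine, DMAP (5 mol%), CH2Cl2, 0 °C to rt
Reagents that add atoms: acetic anhydride, CC(=O)OC(C)=O
Why: DMAP-catalysed acyl transfer to the only hydroxyl group; no bond to C4 is broken, so the R configuration is retained, and the aldehyde and alkenes are untouched.

**Step 4**
Reactants: 8 (2Z,4R)-1-(5-formyl-2-methoxyphenyl)-3,7-dimethylocta-2,6-dien-4-yl acetate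
Product: 9 (2E)-3-{3-[(2Z,4R)-4-acetoxy-3,7-dimethylocta-2,6-dien-1-yl]-4-methoxyphenyl}prop-2-enoic acid
Conditions: malonic acid (2.5 equiv), piperidine (10 mol%), pyridine, 80 °C; then aqueous citric acid
Reagents that add atoms: malonic acid, OC(=O)CC(=O)O
Why: Knoevenagel–Doebner condensation: the aldehyde condenses with malonic acid via its iminium and decarboxylative elimination gives only the E-cinnamic acid as the free acid under weakly basic conditions that an alkyl acetate tolerates.

**Compound list**
1 | (3E)-3,7-dimethylocta-1,3,6-triene ((E)-β-ocimene) | C=C/C(C)=C/CC=C(C)C | starting material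
2 | bis(pinacolato)diboron | CC1(C)OB(OC1(C)C)B1OC(C)(C)C(C)(C)O1 | starting material
3 | 2,2'-[(2Z,4R)-3,7-dimethylocta-2,6-diene-1,4-diyl]bis(4,4,5,5-tetramethyl-1,3,2-dioxaborolane) | CC1(C)OB(C/C=C(/C)[C@@H](CC=C(C)C)B2OC(C)(C)C(C)(C)O2)OC1(C)C | intermediate
4 | (2Z,4R)-3,7-dimethylocta-2,6-diene-1,4-diol | OC/C=C(/C)[C@@H](CC=C(C)C)O | intermediate
5 | (5-formyl-2-methoxyphenyl)boronic acid | COc1ccc(C=O)cc1B(O)O | starting material
6 | 4-methoxy-3-[(4R)-5-methyl-4-(3-methylbut-2-en-1-yl)-4,7-dihydro-1,3,2-dioxaborepin-2-yl]benzaldehyde | COc1ccc(C=O)cc1B1OC/C=C(/C)[C@@H](CC=C(C)C)O1 | intermediate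
7 | 3-[(2Z,4R)-4-hydroxy-3,7-dimethylocta-2,6-dien-1-yl]-4-methoxybenzaldehyde | COc1ccc(C=O)cc1C/C=C(/C)[C@@H](CC=C(C)C)O | intermediate
8 | (2Z,4R)-1-(5-formyl-2-methoxyphenyl)-3,7-dimethylocta-2,6-dien-4-yl acetate | COc1ccc(C=O)cc1C/C=C(/C)[C@@H](CC=C(C)C)OC(C)=O | intermediate
9 | (2E)-3-{3-[(2Z,4R)-4-acetoxy-3,7-dimethylocta-2,6-dien-1-yl]-4-methoxyphenyl}prop-2-enoic acid | COc1ccc(/C=C/C(=O)O)cc1C/C=C(/C)[C@@H](CC=C(C)C)OC(C)=O | target

**Totals**
Total step count: 4. Longest linear sequence: 4.

**Three steps most likely to fail**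

Step 1 (enantioselective 1,4-dioxygenation). The methyl group on the diene next to the new stereocentre may lower the enantioselectivity or divert some material to 1,2-addition. The fallback sets out from 1 and comes back at 4, replacing catalyst control by reagent-controlled ketone reduction:
- Ni(cod)2/PCy3-catalysed 1,4-diboration of 1 with 2 (toluene, 60 °C) gives racemic 2,2'-[(2Z)-3,7-dimethylocta-2,6-diene-1,4-diyl]bis(4,4,5,5-tetramethyl-1,3,2-dioxaborolane) F1.
- H2O2/NaOH oxidises it to racemic (2Z)-3,7-dimethylocta-2,6-diene-1,4-diol F2.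
- TBSCl/imidazole at −20 °C silylates the primary hydroxyl to give racemic (2Z)-1-[(tert-butyldimethylsilyl)oxy]-3,7-dimethylocta-2,6-dien-4-ol F3.
- Dess–Martin periodinane buffered with NaHCO3 oxidises the secondary alcohol to (2Z)-1-[(tert-butyldimethylsilyl)oxy]-3,7-dimethylocta-2,6-dien-4-one F4.
- Corey–Bakshi–Shibata reduction ((S)-2-methyl-CBS-oxazaborolidine, BH3·SMe2, toluene, −40 °C, alkenyl as the large group) gives (2Z,4R)-1-[(tert-butyldimethylsilyl)oxy]-3,7-dimethylocta-2,6-dien-4-ol F5.
- n-Bu4NF in THF removes the silyl group to return 4.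

Step 2 (the proposed new coupling). Ionisation of the boronate may be slow, or the secondary C4–O bond or the Z-alkene may not survive. The fallback sets out from 4 and comes back at 8, bypassing step 3, and relies on the known leaving-group hierarchy of allylic carbonate over allylic acetate:
- Methyl chloroformate/pyridine in CH2Cl2 at −30 °C acylates only the primary hydroxyl to give (2Z,4R)-4-hydroxy-3,7-dimethylocta-2,6-dien-1-yl methyl carbonate F6.
- Ac2O/DMAP gives (2Z,4R)-1-[(methoxycarbonyl)oxy]-3,7-dimethylocta-2,6-dien-4-yl acetate F7.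
- Suzuki–Miyaura coupling of the allylic carbonate with 5 (Pd(PPh3)4, KF, THF, rt to 40 °C) ionises only the carbonate and gives 8 with the olefin geometry retained.

Step 4 (Knoevenagel–Doebner). The electron-rich aldehyde may condense slowly, and prolonged heating with amine could cost some acetate. The fallback sets out from 8 and comes back at 9 by a low-temperature Horner–Wadsworth–Emmons olefination:
- Lithiated trimethylsilyl diethylphosphonoacetate (n-BuLi, THF, −78 to 0 °C) gives trimethylsilyl (2E)-3-{3-[(2Z,4R)-4-acetoxy-3,7-dimethylocta-2,6-dien-1-yl]-4-methoxyphenyl}prop-2-enoate F8.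
- F8 is hydrolysed to 9 during the aqueous citric acid work-up.

**Further compounds**
F1 | step 1 | racemic 2,2'-[(2Z)-3,7-dimethylocta-2,6-diene-1,4-diyl]bis(4,4,5,5-tetramethyl-1,3,2-dioxaborolane) | CC1(C)OB(C/C=C(/C)C(CC=C(C)C)B2OC(C)(C)C(C)(C)O2)OC1(C)C
F2 | step 1 | racemic (2Z)-3,7-dimethylocta-2,6-diene-1,4-diol | OC/C=C(/C)C(O)CC=C(C)C
F3 | step 1 | racemic (2Z)-1-[(tert-butyldimethylsilyl)oxy]-3,7-dimethylocta-2,6-dien-4-ol | CC(C)(C)[Si](C)(C)OC/C=C(/C)C(O)CC=C(C)C
F4 | step 1 | (2Z)-1-[(tert-butyldimethylsilyl)oxy]-3,7-dimethylocta-2,6-dien-4-one | CC(C)(C)[Si](C)(C)OC/C=C(/C)C(=O)CC=C(C)C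
F5 | step 1 | (2Z,4R)-1-[(tert-butyldimethylsilyl)oxy]-3,7-dimethylocta-2,6-dien-4-ol | CC(C)(C)[Si](C)(C)OC/C=C(/C)[C@@H](CC=C(C)C)O
F6 | step 2 | (2Z,4R)-4-hydroxy-3,7-dimethylocta-2,6-dien-1-yl methyl carbonate | COC(=O)OC/C=C(/C)[C@@H](CC=C(C)C)O
F7 | step 2 | (2Z,4R)-1-[(methoxycarbonyl)oxy]-3,7-dimethylocta-2,6-dien-4-yl acetate | COC(=O)OC/C=C(/C)[C@@H](CC=C(C)C)OC(C)=O
F8 | step 4 | trimethylsilyl (2E)-3-{3-[(2Z,4R)-4-acetoxy-3,7-dimethylocta-2,6-dien-1-yl]-4-methoxyphenyl}prop-2-enoate | COc1ccc(/C=C/C(=O)O[Si](C)(C)C)cc1C/C=C(/C)[C@@H](CC=C(C)C)OC(C)=O
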